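**Retrosynthetic overview**

1. Target 20 ← Steglich esterification of alcohol 18 ← desilylation of quinone 17 ← para-oxygenation (C1–H to C1=O) of 1-naphthol 16.
2. 16 ← one-pot assembly from the open-chain diynone 11 and 2-methoxyfuran 12. Ring A (C4a–C5–C6–C7–C8–C8a) closes first by [4+2] cycloaddition and ring-opening aromatisation. Ring B closes second by 6-endo-dig attack of the acetyl carbon (C3) on the distal alkyne carbon (C2), forming C2–C3.
3. Enabling feature: the path C3–C4–C4a–C8a–C1–C2–C1' of the target is an unbranched seven-carbon chain, which is the backbone of a hexa-3,5-diyn-2-one (acetyl = C3/C4, ynone alkyne = C4a/C8a, second alkyne = C1/C2). Ring A carries two para oxygens, one methylated (C5–OMe) and one free (C8–OH), which is what the methoxy group and the ring oxygen of 2-methoxyfuran become.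
4. 11 ← acetylation of terminal diyne 8 ← (S)-diynol 6 ← Noyori asymmetric transfer hydrogenation of diynone 5 ← Weinreb amide 2 + bis-silyl diyne 3. C1' is set at 6 and carried through.

Key step: step 7

Remark: atoms are numbered as in 1,4-naphthoquinone (C1=O peri to C8–OH and bonded to C2 with the side chain, C4=O peri to C5–OMe, C1' = side-chain carbinol carbon). The stereocentre of the target SMILES is read as (S). Compounds 1, 3, 9, 12 and 19 are taken as commercially available.

**Route**

Step 1
Reactants: 1 4-methylpent-3-enoic acid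
Product: 2 N-methoxy-N,4-dimethylpent-3-enamide
Conditions: CDI, CH2Cl2, 0 °C to rt; then MeNH(OMe)·HCl, rt
Reagents that add atoms: N,O-dimethylhydroxylamine hydrochloride, CNOC.Cl
Why: Acyl imidazolide formation and aminolysis (Weinreb amide synthesis) should give the amide under near-neutral conditions that leave the skipped alkene in place.

Step 2
Reactants: 2 N-methoxy-N,4-dimethylpent-3-enamide; 3 1,4-bis(trimethylsilyl)buta-1,3-diyne
Product: 5 8-methyl-1-(trimethylsilyl)non-7-ene-1,3-diyn-5-one, via lithium (trimethylsilyl)butadiynide 4 (not isolated)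
Conditions: 3, MeLi·LiBr (1.0 equiv), THF, 0 °C to rt; then 2, −78 to 0 °C; aq. NH4Cl
Reagents that add atoms: none
Why: Mono-desilylative lithiation of the bis-silyl diyne followed by Weinreb ketone synthesis should stop at the ketone because the chelated tetrahedral adduct survives until work-up.

Step 3
Reactants: 5 8-methyl-1-(trimethylsilyl)non-7-ene-1,3-diyn-5-one
Product: 6 (S)-8-methyl-1-(trimethylsilyl)non-7-ene-1,3-diyn-5-ol
Conditions: Ru[(S,S)-TsDPEN](p-cymene) (cat., base-free amido complex), i-PrOH, rt
Reagents that add atoms: none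
Why: Noyori asymmetric transfer hydrogenation of an alkynyl ketone, in which the alkynyl group acts as the π-substituent, so the (S,S)-catalyst should deliver hydride to the face that gives the (S)-carbinol, and the base-free conditions should leave the skipped enone unisomerised.

Step 4
Reactants: 6 (S)-8-methyl-1-(trimethylsilyl)non-7-ene-1,3-diyn-5-ol
Product: 7 (S)-5-(tert-butyldimethylsilyloxy)-8-methyl-1-(trimethylsilyl)non-7-ene-1,3-diyne
Conditions: TBSCl, imidazole, DMF, rt
Reagents that add atoms: tert-butyldimethylsilyl chloride, CC(C)(C)[Si](C)(C)Cl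
Why: Standard O-silylation of a secondary alcohol, which does not touch the stereocentre.

Step 5
Reactants: 7 (S)-5-(tert-butyldimethylsilyloxy)-8-methyl-1-(trimethylsilyl)non-7-ene-1,3-diyne
Product: 8 (S)-5-(tert-butyldimethylsilyloxy)-8-methylnon-7-ene-1,3-diyne
Conditions: K2CO3 (cat.), MeOH, 0 °C to rt; used directly
Reagents that add atoms: none
Why: Methanolysis of the C(sp)–SiMe3 bond is selective over the O–TBS ether and is too mildly basic to epimerise the propargylic centre.

Step 6
Reactants: 8 (S)-5-(tert-butyldimethylsilyloxy)-8-methylnon-7-ene-1,3-diyne; 9 N-methoxy-N-methylacetamide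
Product: 11 (S)-7-(tert-butyldimethylsilyloxy)-10-methylundec-9-ene-3,5-diyn-2-one, via lithium diynide 10 (not isolated)
Conditions: n-BuLi (1.0 equiv), THF, −78 °C; then 9, −78 to 0 °C; aq. NH4Cl
Reagents that add atoms: none
Why: Deprotonation of the terminal diyne is far faster than any other lithiation at −78 °C, and acylation of the acetylide by the Weinreb amide (Weinreb ketone synthesis) should give the methyl ynone without over-addition.

Step 7
Reactants: 11 (S)-7-(tert-butyldimethylsilyloxy)-10-methylundec-9-ene-3,5-diyn-2-one; 12 2-methoxyfuran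
Product: 16 5-(tert-butyldimethylsilyloxy)-3-[(S)-1-(tert-butyldimethylsilyloxy)-4-methylpent-3-enyl]-8-methoxynaphthalen-1-ol, via oxanorbornadiene cycloadduct 13 (not isolated), via phenol 14 (not isolated), via aryl silyl ether 15 (not isolated)
Conditions: 12 (1.2 equiv), toluene, 0 °C to rt; then THF, KHMDS (1.0 equiv), −78 °C, TBSCl, to 0 °C; then KHMDS (1.1 equiv), −78 to 0 °C; aq. NH4Cl
Reagents that add atoms: tert-butyldimethylsilyl chloride, CC(C)(C)[Si](C)(C)Cl
Why: 2-Methoxyfuran 12 should add as the diene across the ynone triple bond of 11, its unsubstituted C5 (the nucleophilic terminus) bonding to the ynone β-carbon, and the 1-methoxy-7-oxanorbornadiene 13 should open at the methoxy-bearing bridgehead and lose the other bridgehead proton to give phenol 14, which is capped as 15 before the potassium enolate of the acetyl group attacks the distal alkyne carbon and the adduct tautomerises to the naphtholate of 16. The closest known reaction types are the phenol synthesis from 2-methoxyfuran and acetylenic ketones or esters and the KHMDS-promoted cyclisation of ortho-alkynyl acetophenones to 3-substituted 1-naphthols. Ring A is closed by an intermolecular [4+2] cycloaddition (bonds C5–C4a and C8–C8a) followed by ring-opening aromatisation, and ring B by a 6-endo-dig carbocyclisation that forms C2–C3. No new stereocentre remains: the two bridgehead centres of 13 arise as a diastereomer mixture that converges on one arene, and C1' is only carried through. The step needs the regiochemistry OMe next to the acetyl-bearing carbon and OH next to the alkynyl-bearing carbon, which the donor–acceptor match of the methoxy-activated furan terminus and the acetyl-activated alkyne carbon secures, and it needs cycloaddition at the ynone triple bond only, which is the only one conjugated to the carbonyl. It further needs C-attack in the 6-endo mode without loss of configuration at C1', which the aromatic product, the in-plane reach of the enolate carbon and the use of one equivalent of base at low temperature (no deprotonation of the propargylic C–H) should secure, while the silylation stage removes the phenoxide that would deactivate the alkyne or close to a benzofuran.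

Step 8
Reactants: 16 5-(tert-butyldimethylsilyloxy)-3-[(S)-1-(tert-butyldimethylsilyloxy)-4-methylpent-3-enyl]-8-methoxynaphthalen-1-ol
Product: 17 8-(tert-butyldimethylsilyloxy)-2-[(S)-1-(tert-butyldimethylsilyloxy)-4-methylpent-3-enyl]-5-methoxynaphthalene-1,4-dione
Conditions: Co(salen) (salcomine, cat.), O2 (1 atm), MeCN, rt
Reagents that add atoms: dioxygen, O=O
Why: Cobalt–dioxygen para-oxygenation of a 1-naphthol to the 1,4-naphthoquinone should act only on the single free phenol, so the quinone is forced into ring B while the silylated and methylated ring A stays aromatic.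

Step 9
Reactants: 17 8-(tert-butyldimethylsilyloxy)-2-[(S)-1-(tert-butyldimethylsilyloxy)-4-methylpent-3-enyl]-5-methoxynaphthalene-1,4-dione
Product: 18 8-hydroxy-2-[(S)-1-hydroxy-4-methylpent-3-enyl]-5-methoxynaphthalene-1,4-dione
Conditions: HF·pyridine, pyridine/THF, 0 °C to rt
Reagents that add atoms: none
Why: Buffered fluoride should cleave both the aryl and the secondary alkyl silyl ether at silicon without base that would attack the quinone and without acid strong enough to ionise the allylic carbinol.

Step 10
Reactants: 18 8-hydroxy-2-[(S)-1-hydroxy-4-methylpent-3-enyl]-5-methoxynaphthalene-1,4-dione; 19 3-methylbut-2-enoic acid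
Product: 20 (S)-1-(8-hydroxy-5-methoxy-1,4-dioxo-1,4-dihydronaphthalen-2-yl)-4-methylpent-3-enyl 3-methylbut-2-enoate
Conditions: DCC, DMAP (cat.), CH2Cl2, 0 °C to rt
Reagents that add atoms: none
Why: Steglich esterification should acylate only the secondary alcohol, because the C8 hydroxyl is held in a hydrogen bond to the C1 carbonyl, and acylation at oxygen leaves the (S)-centre untouched.

**Compound list**

1 | 4-methylpent-3-enoic acid | CC(C)=CCC(=O)O | starting material
2 | N-methoxy-N,4-dimethylpent-3-enamide | CC(C)=CCC(=O)N(C)OC | intermediate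
3 | 1,4-bis(trimethylsilyl)buta-1,3-diyne | C[Si](C)(C)C#CC#C[Si](C)(C)C | starting material
4 | lithium (trimethylsilyl)butadiynide | [Li]C#CC#C[Si](C)(C)C | intermediate
5 | 8-methyl-1-(trimethylsilyl)non-7-ene-1,3-diyn-5-one | C[Si](C)(C)C#CC#CC(=O)CC=C(C)C | intermediate
6 | (S)-8-methyl-1-(trimethylsilyl)non-7-ene-1,3-diyn-5-ol | C[Si](C)(C)C#CC#C[C@H](CC=C(C)C)O | intermediate
7 | (S)-5-(tert-butyldimethylsilyloxy)-8-methyl-1-(trimethylsilyl)non-7-ene-1,3-diyne | C[Si](C)(C)C#CC#C[C@H](CC=C(C)C)O[Si](C)(C)C(C)(C)C | intermediate
8 | (S)-5-(tert-butyldimethylsilyloxy)-8-methylnon-7-ene-1,3-diyne | C#CC#C[C@H](CC=C(C)C)O[Si](C)(C)C(C)(C)C | intermediate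
9 | N-methoxy-N-methylacetamide | CC(=O)N(C)OC | starting material
10 | lithium diynide of 8 | [Li]C#CC#C[C@H](CC=C(C)C)O[Si](C)(C)C(C)(C)C | intermediate
11 | (S)-7-(tert-butyldimethylsilyloxy)-10-methylundec-9-ene-3,5-diyn-2-one | CC(=O)C#CC#C[C@H](CC=C(C)C)O[Si](C)(C)C(C)(C)C | intermediate
12 | 2-methoxyfuran | COc1ccco1 | starting material
13 | 2-acetyl-3-[(S)-3-(tert-butyldimethylsilyloxy)-6-methylhept-5-en-1-ynyl]-1-methoxy-7-oxabicyclo[2.2.1]hepta-2,5-diene (both bridgehead diastereomers) | COC12C=CC(O1)C(C#C[C@H](CC=C(C)C)O[Si](C)(C)C(C)(C)C)=C2C(C)=O | intermediate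
14 | 1-{2-[(S)-3-(tert-butyldimethylsilyloxy)-6-methylhept-5-en-1-ynyl]-3-hydroxy-6-methoxyphenyl}ethanone | COc1ccc(O)c(C#C[C@H](CC=C(C)C)O[Si](C)(C)C(C)(C)C)c1C(C)=O | intermediate
15 | 1-{3-(tert-butyldimethylsilyloxy)-2-[(S)-3-(tert-butyldimethylsilyloxy)-6-methylhept-5-en-1-ynyl]-6-methoxyphenyl}ethanone | COc1ccc(O[Si](C)(C)C(C)(C)C)c(C#C[C@H](CC=C(C)C)O[Si](C)(C)C(C)(C)C)c1C(C)=O | intermediate
16 | 5-(tert-butyldimethylsilyloxy)-3-[(S)-1-(tert-butyldimethylsilyloxy)-4-methylpent-3-enyl]-8-methoxynaphthalen-1-ol | COc1ccc(O[Si](C)(C)C(C)(C)C)c2cc(cc(O)c12)[C@H](CC=C(C)C)O[Si](C)(C)C(C)(C)C | intermediate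
17 | 8-(tert-butyldimethylsilyloxy)-2-[(S)-1-(tert-butyldimethylsilyloxy)-4-methylpent-3-enyl]-5-methoxynaphthalene-1,4-dione | COc1ccc(O[Si](C)(C)C(C)(C)C)c2c1C(=O)C=C([C@H](CC=C(C)C)O[Si](C)(C)C(C)(C)C)C2=O | intermediate
18 | 8-hydroxy-2-[(S)-1-hydroxy-4-methylpent-3-enyl]-5-methoxynaphthalene-1,4-dione | COc1ccc(O)c2c1C(=O)C=C([C@H](CC=C(C)C)O)C2=O | intermediate
19 | 3-methylbut-2-enoic acid | CC(C)=CC(=O)O | starting material
20 | (S)-1-(8-hydroxy-5-methoxy-1,4-dioxo-1,4-dihydronaphthalen-2-yl)-4-methylpent-3-enyl 3-methylbut-2-enoate | COc1ccc(O)c2c1C(=O)C=C([C@H](CC=C(C)C)OC(=O)C=C(C)C)C2=O | target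

**Totals**

Total step count: 10. Longest linear sequence: 10 steps (1 to 20).

**Steps most likely to fail**

Step 7. In the strongly basic last stage the propargylic C–H of 15 may be removed, and alkyne-to-allene isomerisation would erode the configuration at C1'. The enolate may also close through oxygen instead of carbon. The fallback sets out from 15, which is isolated by stopping the one-pot sequence after the silylation stage. TMSOTf and Et3N (CH2Cl2, 0 °C) should convert 15 into the trimethylsilyl enol ether F1. F1 is then cyclised under neutral conditions by electrophilic activation of the alkyne (cat. [Rh(CO)2Cl]2 or W(CO)5(thf), toluene), the known 6-endo-dig cycloaromatisation of ortho-alkynylaryl silyl enol ethers, to the 1-(trimethylsilyloxy)naphthalene F2. Brief methanolysis of the labile aryl O–SiMe3 bond (citric acid, MeOH, 0 °C) returns to the route at 16.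

Step 8. Oxygenation at C1, which is flanked by the peri silyloxy group and the branched side chain, may be slow, so that ortho-oxygenation or oxidative coupling of the naphthoxyl radical competes. The fallback sets out from 16 and uses a two-electron oxidative dearomatisation with solvent capture: PhI(OAc)2 in MeOH at 0 °C should give the para-quinone monoketal F3. Mild hydrolysis of the ketal (dilute AcOH in THF/H2O) then returns to the route at 17.

Step 3. The skipped enone 5 may isomerise into conjugation before it is reduced, or facial discrimination in the hydride transfer may be insufficient. The fallback builds the carbinol by C–C bond formation instead of ketone reduction and sets out from 2 and 3. DIBAL-H (THF, −78 °C) should reduce 2 to 4-methylpent-3-enal F4, which is used cold without purification. Separately, 3 is mono-desilylated (MeLi·LiBr, THF, then aq. NH4Cl) to buta-1,3-diynyl(trimethyl)silane F5. Zinc–ProPhenol-catalysed enantioselective alkynylation of F4 with F5 (Me2Zn, the ProPhenol antipode that delivers the (S)-carbinol, Ph3PO, toluene, 0 °C) should give 6 directly, where the fallback rejoins the route.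

**Further compounds**

F1 | step 7 | 1-{3-(tert-butyldimethylsilyloxy)-2-[(S)-3-(tert-butyldimethylsilyloxy)-6-methylhept-5-en-1-ynyl]-6-methoxyphenyl}-1-(trimethylsilyloxy)ethene | COc1ccc(O[Si](C)(C)C(C)(C)C)c(C#C[C@H](CC=C(C)C)O[Si](C)(C)C(C)(C)C)c1C(=C)O[Si](C)(C)C
F2 | step 7 | {5-(tert-butyldimethylsilyloxy)-3-[(S)-1-(tert-butyldimethylsilyloxy)-4-methylpent-3-enyl]-8-methoxynaphthalen-1-yl}oxy(trimethyl)silane | COc1ccc(O[Si](C)(C)C(C)(C)C)c2cc(cc(O[Si](C)(C)C)c12)[C@H](CC=C(C)C)O[Si](C)(C)C(C)(C)C
F3 | step 8 | 5-(tert-butyldimethylsilyloxy)-3-[(S)-1-(tert-butyldimethylsilyloxy)-4-methylpent-3-enyl]-4,4,8-trimethoxynaphthalen-1(4H)-one | COc1ccc(O[Si](C)(C)C(C)(C)C)c2c1C(=O)C=C([C@H](CC=C(C)C)O[Si](C)(C)C(C)(C)C)C2(OC)OC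
F4 | step 3 | 4-methylpent-3-enal | CC(C)=CCC=O
F5 | step 3 | buta-1,3-diynyl(trimethyl)silane | C[Si](C)(C)C#CC#C
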